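**Strategy.** The route rests on disconnecting the C3–C3a bond of the dihydrofuran ring (O1–C2–C3–C3a–C7a). C3a lies para to the C6 carbonyl oxygen of the six-membered ring and next to the ether-bearing C7a, so that ring can be carried as a flat phenol, while C3 is benzylic to the trimethoxyphenyl ring. In the key step acid ionises a lactate-derived benzylic alcohol; ipso attack by the allyl-bearing phenol carbon closes the five-membered ring, dearomatises the six-membered ring to a dienone and sets C3 and quaternary C3a from C2. The precursor is an aryl ether whose O-allyl group first masks the phenol and then moves to carbon by para-Claisen rearrangement. A final conjugate reduction sets C5.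

Key step: step 7

Remark: locants O1, C2, C3, C3a, C4–C7, C7a are those of the benzofuranone skeleton of the target. The carbinol centre made in step 6 (16, F2) and the transient ring centres of dienones 10–12 are mixtures and are drawn without configuration; the carbinol centre becomes a planar cation in step 7. Compound 14 is taken as its commercial THF solution.

Step 1
Reactants: 1 2,6-dimethoxyphenol (syringol); 2 allyl bromide
Product: 3 2-(allyloxy)-1,3-dimethoxybenzene
Conditions: K2CO3, acetone, reflux
Reagents that add atoms: none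
Why: Williamson ether synthesis (SN2 of the phenoxide on allyl bromide); the allyl group masks the oxygen that becomes the C6 carbonyl and is the future C3a substituent.

Step 2
Reactants: 3 2-(allyloxy)-1,3-dimethoxybenzene
Product: 5 3-(allyloxy)-2,4-dimethoxybenzaldehyde, via iminium chloride 4 (not isolated)
Conditions: POCl3, DMF, 0 → 75 °C; then aq NaOH, 0 °C
Reagents that add atoms: N,N-dimethylformamide, CN(C)C=O; water, O
Why: Vilsmeier–Haack formylation should go to the ring position ortho to one methoxy group and para to the other, as with 1,2,3-trimethoxybenzene, and aqueous base hydrolyses iminium salt 4 to the aldehyde.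

Step 3
Reactants: 5 3-(allyloxy)-2,4-dimethoxybenzaldehyde
Product: 7 3-(allyloxy)-2,4-dimethoxyphenol, via aryl formate 6 (not isolated)
Conditions: mCPBA, CH2Cl2, 0 °C → rt; then MeOH, Et3N (cat.), rt
Reagents that add atoms: mCPBA (3-chloroperoxybenzoic acid), O=C(OO)c1cccc(Cl)c1
Why: Baeyer–Villiger oxidation of an electron-rich benzaldehyde (Dakin-type) with aryl migration gives formate 6, whose methanolysis frees the phenol that will carry O1; the terminal alkene should be epoxidised far more slowly.

Step 4
Reactants: 7 3-(allyloxy)-2,4-dimethoxyphenol; 8 ethyl (S)-lactate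
Product: 9 ethyl (2R)-2-[3-(allyloxy)-2,4-dimethoxyphenoxy]propanoate
Conditions: PPh3, DIAD, THF, 0 °C → rt
Reagents that add atoms: none
Why: Mitsunobu etherification proceeds by SN2 with inversion, turning the S carbinol of the lactate into the R aryl ether centre that becomes C2 of the target.

Step 5
Reactants: 9 ethyl (2R)-2-[3-(allyloxy)-2,4-dimethoxyphenoxy]propanoate
Product: 13 ethyl (2R)-2-(6-allyl-3-hydroxy-2,4-dimethoxyphenoxy)propanoate, via ortho-dienone 10 (not isolated), via regioisomeric ortho-dienone 11 (not isolated), via para-dienone 12 (not isolated)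
Conditions: Ph2O, 200 °C, Ar
Reagents that add atoms: none
Why: para-Claisen rearrangement, known for allyl 2,6-dimethoxyphenyl ethers: a [3,3] shift to a methoxy-blocked ortho carbon (10 or 11), a Cope [3,3] shift to the free para carbon (12) and tautomerisation, in a neutral solvent that should leave the ester-bearing stereocentre untouched.

Step 6
Reactants: 13 ethyl (2R)-2-(6-allyl-3-hydroxy-2,4-dimethoxyphenoxy)propanoate; 14 3,4,5-trimethoxyphenylmagnesium bromide
Product: 16 4-allyl-3-{[(2R)-1-hydroxy-1-(3,4,5-trimethoxyphenyl)propan-2-yl]oxy}-2,6-dimethoxyphenol, via aldehyde 15 (not isolated)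
Conditions: i-Bu2AlH (2.2 equiv), CH2Cl2, −78 °C; then 14 (3 equiv), THF, −78 → 0 °C; aq potassium sodium tartrate
Reagents that add atoms: none
Why: Partial reduction of the ester to its aluminium hemiacetal and Grignard addition to aldehyde 15 as it is released avoid isolating the epimerisable α-aryloxy aldehyde; one hydride equivalent is consumed by the phenol, and the carbinol centre is left as a mixture because step 7 ionises it.

Step 7
Reactants: 16 4-allyl-3-{[(2R)-1-hydroxy-1-(3,4,5-trimethoxyphenyl)propan-2-yl]oxy}-2,6-dimethoxyphenol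
Product: 17 (2R,3S,3aR)-3a-allyl-5,7-dimethoxy-2-methyl-3-(3,4,5-trimethoxyphenyl)-3,3a-dihydro-1-benzofuran-6(2H)-one
Conditions: TfOH (5 mol %), (CF3)2CHOH/CH2Cl2 (1:4), 0.005 M, −20 → 0 °C; then Et3N
Reagents that add atoms: none
Why: Acid ionises the benzylic alcohol (both carbinol epimers converge) to a 3,4,5-trimethoxybenzyl-type cation at C3, which is attacked ipso by C3a, the allyl-bearing ring carbon para to the free hydroxyl and ortho to the ether oxygen, and loss of the phenolic proton from the arenium ion gives the cross-conjugated dienone. The closest known reaction type is the acid-promoted intramolecular ipso-Friedel–Crafts alkylation of para-substituted phenols to cyclohexadienones, run here dehydratively in a fluorinated alcohol. The dihydrofuran ring closes by cation–arene attack through a five-membered envelope transition state in which the attacked C3a–C7a bond is endocyclic and C3a–C4 exocyclic, the geometry of Friedel–Crafts closures to indanes and dihydrobenzofurans. C3 is controlled by the lactate-derived C2, because allylic strain keeps the C2–H and not the methyl group beside the aryl group of the planar cation, so the aryl group ends trans to the methyl group; C3a is controlled by the aryl group taking the exo position, away from the face of the phenol ring and over the allyl group that bends away, which should place aryl and allyl cis. The step needs ipso attack at C3a in preference to attack at the methoxy-bearing C7 and to loss of the C2 proton from the cation; the para hydroxyl makes C3a the most nucleophilic site and its O–H loss is immediate, and the non-basic, non-nucleophilic medium, low temperature and high dilution should suppress elimination and intermolecular alkylation.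

Step 8
Reactants: 17 (2R,3S,3aR)-3a-allyl-5,7-dimethoxy-2-methyl-3-(3,4,5-trimethoxyphenyl)-3,3a-dihydro-1-benzofuran-6(2H)-one
Product: 19 (2R,3S,3aS,5S)-3a-allyl-5,7-dimethoxy-2-methyl-3-(3,4,5-trimethoxyphenyl)-3,3a,4,5-tetrahydro-1-benzofuran-6(2H)-one (CNP0136253.1), via C5 epimer 18 (not isolated)
Conditions: [(Ph3P)CuH]6 (0.4 equiv), H2O (5 equiv), benzene, rt; then DBU (0.2 equiv), toluene, rt
Reagents that add atoms: none
Why: Conjugate reduction by the copper hydride should deliver hydride only to C4 of the less substituted α-methoxy enone (the C7=C7a arm is a vinylogous ester and the allyl alkene is unactivated), and DBU then equilibrates the epimerisable C5 centre to the equatorial methoxy group, trans to the pseudoaxial allyl group on C3a, which is the 5S configuration.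

**Compound list**

1 | 2,6-dimethoxyphenol (syringol) | COc1cccc(OC)c1O | starting material
2 | allyl bromide | C=CCBr | starting material
3 | 2-(allyloxy)-1,3-dimethoxybenzene | C=CCOc1c(OC)cccc1OC | intermediate
4 | [3-(allyloxy)-2,4-dimethoxybenzylidene]dimethylammonium chloride | C=CCOc1c(OC)ccc(C=[N+](C)C)c1OC.[Cl-] | intermediate
5 | 3-(allyloxy)-2,4-dimethoxybenzaldehyde | C=CCOc1c(OC)ccc(C=O)c1OC | intermediate
6 | 3-(allyloxy)-2,4-dimethoxyphenyl formate | C=CCOc1c(OC)ccc(OC=O)c1OC | intermediate
7 | 3-(allyloxy)-2,4-dimethoxyphenol | C=CCOc1c(OC)ccc(O)c1OC | intermediate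
8 | ethyl (S)-lactate | C[C@H](O)C(=O)OCC | starting material
9 | ethyl (2R)-2-[3-(allyloxy)-2,4-dimethoxyphenoxy]propanoate | C[C@@H](Oc1ccc(OC)c(OCC=C)c1OC)C(=O)OCC | intermediate
10 | ethyl (2R)-2-[(4-allyl-2,4-dimethoxy-3-oxocyclohexa-1,5-dien-1-yl)oxy]propanoate | C[C@@H](OC1=C(OC)C(=O)C(CC=C)(OC)C=C1)C(=O)OCC | intermediate
11 | ethyl (2R)-2-[(6-allyl-4,6-dimethoxy-5-oxocyclohexa-1,3-dien-1-yl)oxy]propanoate | C[C@@H](OC1=CC=C(OC)C(=O)C1(CC=C)OC)C(=O)OCC | intermediate
12 | ethyl (2R)-2-[(6-allyl-2,4-dimethoxy-3-oxocyclohexa-1,4-dien-1-yl)oxy]propanoate | C[C@@H](OC1=C(OC)C(=O)C(OC)=CC1CC=C)C(=O)OCC | intermediate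
13 | ethyl (2R)-2-(6-allyl-3-hydroxy-2,4-dimethoxyphenoxy)propanoate | C[C@@H](Oc1c(CC=C)cc(OC)c(O)c1OC)C(=O)OCC | intermediate
14 | 3,4,5-trimethoxyphenylmagnesium bromide | COc1cc([Mg]Br)cc(OC)c1OC | starting material
15 | (2R)-2-(6-allyl-3-hydroxy-2,4-dimethoxyphenoxy)propanal | C[C@@H](Oc1c(CC=C)cc(OC)c(O)c1OC)C=O | intermediate
16 | 4-allyl-3-{[(2R)-1-hydroxy-1-(3,4,5-trimethoxyphenyl)propan-2-yl]oxy}-2,6-dimethoxyphenol (carbinol epimers) | C[C@@H](Oc1c(CC=C)cc(OC)c(O)c1OC)C(O)c1cc(OC)c(OC)c(OC)c1 | intermediate
17 | (2R,3S,3aR)-3a-allyl-5,7-dimethoxy-2-methyl-3-(3,4,5-trimethoxyphenyl)-3,3a-dihydro-1-benzofuran-6(2H)-one | C=CC[C@@]12C=C(OC)C(=O)C(OC)=C1O[C@H](C)[C@H]2c1cc(OC)c(OC)c(OC)c1 | intermediate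
18 | (2R,3S,3aS,5R)-3a-allyl-5,7-dimethoxy-2-methyl-3-(3,4,5-trimethoxyphenyl)-3,3a,4,5-tetrahydro-1-benzofuran-6(2H)-one | C=CC[C@@]12C[C@@H](OC)C(=O)C(OC)=C1O[C@H](C)[C@H]2c1cc(OC)c(OC)c(OC)c1 | intermediate
19 | (2R,3S,3aS,5S)-3a-allyl-5,7-dimethoxy-2-methyl-3-(3,4,5-trimethoxyphenyl)-3,3a,4,5-tetrahydro-1-benzofuran-6(2H)-one | C=CC[C@@]12C[C@H](OC)C(=O)C(OC)=C1O[C@H](C)[C@H]2c1cc(OC)c(OC)c(OC)c1 | target

**Step count and risks**

Total step count: 8. Longest linear sequence: 8 steps (1 → 19).

Steps most likely to fail:

Step 7. After ionisation the cation may lose the C2 proton (or undergo a 1,2-hydride shift) to an enol ether that is hydrolysed with cleavage of the aryl ether before the strained ipso attack takes place. The facial selectivity at C3a (aryl exo against endo) may also be poor. The fallback sets out from 13 and comes back at 17, and replaces the free cation by a neutral p-quinone methide. The ester is reduced as in step 6 (aldehyde 15), but the aldehyde is trapped with lithium 4-lithio-2,6-dimethoxyphenoxide F1 (from 4-bromo-2,6-dimethoxyphenol and t-BuLi, THF, −78 °C) to give 4-allyl-3-{[(2R)-1-hydroxy-1-(4-hydroxy-3,5-dimethoxyphenyl)propan-2-yl]oxy}-2,6-dimethoxyphenol F2. Catalytic diphenyl phosphate in CH2Cl2 should dehydrate the 4-hydroxybenzyl alcohol to 4-[(2R)-2-(6-allyl-3-hydroxy-2,4-dimethoxyphenoxy)propylidene]-2,6-dimethoxycyclohexa-2,5-dien-1-one F3. This is expected to close by intramolecular 1,6-conjugate addition of C3a to give (2R,3S,3aR)-3a-allyl-3-(4-hydroxy-3,5-dimethoxyphenyl)-5,7-dimethoxy-2-methyl-3,3a-dihydro-1-benzofuran-6(2H)-one F4. Methylation of the one remaining phenol (MeI, K2CO3, acetone) would give 17.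

Step 8. Hydride may add 1,2 to the C6 carbonyl, giving a dienol prone to rearrangement, or add too slowly to the neopentyl-type C4. The C5 epimers may also fail to converge. The fallback sets out from 17 and comes back at 19, and separates hydride delivery from C5 protonation. Catalytic RhCl(PPh3)3 with Et3SiH (benzene, 50 °C) should give by 1,4-hydrosilylation the isolable (2R,3S,3aS)-3a-allyl-5,7-dimethoxy-2-methyl-6-[(triethylsilyl)oxy]-3-(3,4,5-trimethoxyphenyl)-2,3,3a,4-tetrahydro-1-benzofuran F5. Desilylation with TBAF/AcOH in THF followed by DBU in toluene would then give 19 under equilibrating conditions.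

Step 5. At 200 °C the centre next to the ester may partly racemise, and the ortho-dienone intermediates may be diverted (loss of methanol, abnormal Claisen products). The fallback sets out from 9 and comes back at 13, and puts the allyl group on carbon by cross-coupling instead of by sigmatropic shifts. Pd(PPh3)4 (cat.) with morpholine in THF removes the O-allyl group to give ethyl (2R)-2-(3-hydroxy-2,4-dimethoxyphenoxy)propanoate F6. NBS in CH2Cl2 at −78 °C should brominate para to the free hydroxyl to give ethyl (2R)-2-(6-bromo-3-hydroxy-2,4-dimethoxyphenoxy)propanoate F7. Stille coupling with allyltributylstannane (Pd(PPh3)4, toluene, 100 °C) would give 13.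

**Further compounds**

F1 | step 7 | lithium 4-lithio-2,6-dimethoxyphenoxide | [Li]Oc1c(OC)cc([Li])cc1OC
F2 | step 7 | 4-allyl-3-{[(2R)-1-hydroxy-1-(4-hydroxy-3,5-dimethoxyphenyl)propan-2-yl]oxy}-2,6-dimethoxyphenol | C[C@@H](Oc1c(CC=C)cc(OC)c(O)c1OC)C(O)c1cc(OC)c(O)c(OC)c1
F3 | step 7 | 4-[(2R)-2-(6-allyl-3-hydroxy-2,4-dimethoxyphenoxy)propylidene]-2,6-dimethoxycyclohexa-2,5-dien-1-one | C[C@@H](Oc1c(CC=C)cc(OC)c(O)c1OC)C=C1C=C(OC)C(=O)C(OC)=C1
F4 | step 7 | (2R,3S,3aR)-3a-allyl-3-(4-hydroxy-3,5-dimethoxyphenyl)-5,7-dimethoxy-2-methyl-3,3a-dihydro-1-benzofuran-6(2H)-one | C=CC[C@@]12C=C(OC)C(=O)C(OC)=C1O[C@H](C)[C@H]2c1cc(OC)c(O)c(OC)c1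
F5 | step 8 | (2R,3S,3aS)-3a-allyl-5,7-dimethoxy-2-methyl-6-[(triethylsilyl)oxy]-3-(3,4,5-trimethoxyphenyl)-2,3,3a,4-tetrahydro-1-benzofuran | C=CC[C@@]12CC(OC)=C(O[Si](CC)(CC)CC)C(OC)=C1O[C@H](C)[C@H]2c1cc(OC)c(OC)c(OC)c1
F6 | step 5 | ethyl (2R)-2-(3-hydroxy-2,4-dimethoxyphenoxy)propanoate | C[C@@H](Oc1ccc(OC)c(O)c1OC)C(=O)OCC
F7 | step 5 | ethyl (2R)-2-(6-bromo-3-hydroxy-2,4-dimethoxyphenoxy)propanoate | C[C@@H](Oc1c(Br)cc(OC)c(O)c1OC)C(=O)OCC
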